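**Assumption (one line):** the target has no stereocentre and the C2–C1′ axis (flanked on the pyranone side only by O1 and C3–H) is not expected to be configurationally stable, so the compound is achiral and "single enantiomer" is read as "the single constitution given".

Ring-B locants follow the target throughout: C1′ is bound to C2, C2′ carries OMe, C3′ and C6′ carry OH. In the IUPAC names of 7–10 the same two oxygens appear as the 5- and 2-substituents of the phenyl group.

## The problem

The target is a flavone whose two benzene rings carry seven oxygens, four as free OH (C5, C7, C3′, C6′) and three as OMe (C6, C8, C2′). Ring A is pentasubstituted with alternating OH/OMe. Ring B is 1,2,3,4-tetrasubstituted, with C1′ flanked by OMe (C2′) and OH (C6′), so the C2–C1′ bond is di-ortho-substituted and no simple building block has this pattern. Any plan that makes OMe groups by O-methylation or selective demethylation has to tell apart phenols of very similar reactivity. The sensitive elements are the B-ring hydroquinone (C3′-OH and C6′-OH are para, easily oxidised), the pyranone (opened by strong base, Wessely–Moser rearrangement), and the C6′ oxygen, which could close the pyranone from the wrong ring at the 1,3-diketone stage.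

Two features of the structure can be used. First, C6 and C8 are the two ring-A carbons ortho/para to the 5- and 7-hydroxyls and carry the same substituent, so they can be functionalised as a pair and Wessely–Moser scrambling is degenerate. Second, and decisive for the key step: the C3′/C6′ para-dihydroxy pair of ring B together with the bond from C1′ to C2, the β-carbon of the C2=C3–C4=O enone. In the derived p-quinone, C2′ is β to the C6′ carbonyl and is also the terminus of the vinylogous acceptor C2′=C1′–C2=C3–C4=O. The carbon that must carry OMe is therefore the most electrophilic carbon of the oxidised ring.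

## Retrosynthesis

**C2′–OMe bond (13 ⇒ 10).** The C2′–O bond is cut, not the O–CH3 bond. Target 13 is the formal adduct of methanol to p-quinone 11, which is the two-electron oxidation product of hydroquinone 10; the adduct is expected to be oxidised on to methoxyquinone 12 and is returned to 13 by reduction. The neighbouring cuts are worse: O-methylation would need one of three B-ring hydroxyls (and two A-ring hydroxyls) to be singled out, and cutting C2–C1′ first would demand a contiguously tetrasubstituted B-ring reagent. Precursor 10 has an unadorned 2,5-dihydroxyphenyl ring that comes from gentisic acid. The forward reaction must oxidise ring B only, add methanol at C2′ and not at C4′/C5′, and stop after one addition.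

**B-ring O–benzyl bonds (10 ⇒ 9).** The two hydroquinone oxygens are the only protected positions in the route. They are masked because a free hydroquinone would be oxidised by NBS and by copper salts in base. Benzyl is chosen over methyl because it must come off without touching three aryl methyl ethers. The forward reaction is a hydrogenolysis that must spare the C2=C3 bond.

**C6–OMe and C8–OMe bonds (9 ⇒ 8 ⇒ 7).** Both ring-A C–O bonds are cut back to C–Br (8) and then to C–H (7). The alternative, a pre-oxygenated acetophenone, would carry five differentiated oxygens on one ring and costs many steps. Here the free 5- and 7-hydroxyls direct bromination to exactly C6 and C8, and the phenoxide dianion carries the copper-mediated methoxylation. Precursor 7 has a plain phloroglucinol-type A ring. The forward reactions need double substitution without debromination.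

**Pyranone ring (7 ⇒ 5 + 4).** The C2–C3 bond (C-acylation of a ketone enolate) and the O1–C2 bond (cyclodehydration) are cut. This gives commercial 2,4,6-trihydroxyacetophenone 5, used without protection, and aroyl chloride 4. Ketone 5 is symmetric, so either ortho-hydroxyl closes to the same chromone through diketone 6, and the benzylated C6′ oxygen cannot compete. A chalcone route would add an oxidation and A-ring protection.

**Aroyl chloride (4 ⇒ 3 ⇒ 1).** Acid chloride 4 comes from acid 3, which comes from gentisic acid 1 by perbenzylation to ester 2 and saponification.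

## Roads not taken

**Alternative 1:** (the obvious route) Cut C2–C3/O1–C2 with every oxygen already in place. Claisen–Schmidt condensation of acetophenone A1 with aldehyde A2 gives chalcone A3; I2/DMSO oxidative cyclisation gives the tetrabenzyl flavone A4; hydrogenolysis gives the target. The forward key step is standard, but all the difficulty moves into the building blocks. A1 needs a pentaoxygenated benzene with three kinds of oxygen told apart, and A2 needs directed metalation of a protected methoxyhydroquinone. The route is several steps longer and carries four benzyl groups instead of two. The chosen plan never has to discriminate between hydroxyls, because each OMe enters as a C–O bond at a carbon that the free hydroxyls themselves activate.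

**Alternative 2:** Cut C2–C1′. Chromone A5 is zincated at C2 (TMPZnCl·LiCl) to A6, a polarity reversal of the electrophilic C2, and Negishi coupling with iodide A7 gives A4. This is convergent, but the coupling joins a di-ortho-substituted aryl iodide to a hindered heteroaryl zinc. A5 lacks a 2-substituent and is more prone to ring-opening by methoxide during its own preparation. Both partners need protecting groups and separate multi-step syntheses, so the oxygen-differentiation problem is unchanged.

**Alternative 3:** Cut the C3′–O bond. Late para-hydroxylation of the 6′-phenol of A8 by Elbs persulfate oxidation through aryl sulfate A9, then hydrolysis, copies a plausible biosynthetic order. It needs a B-ring block in which OMe and OH are already differentiated. The persulfate step relies on attack of a phenoxide on peroxydisulfate, and the acidic syringol-type 7-OH of ring A is a competing site for one-electron oxidation. In the chosen plan the oxidation is a two-electron hydroquinone-to-quinone step well below the potential of ring A, and it uses a symmetric, cheaper B-ring block.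

Key step: step 7

## Route

**Step 1**
Reactants: 1 2,5-dihydroxybenzoic acid (gentisic acid)
Product: 3 2,5-bis(benzyloxy)benzoic acid, via benzyl ester 2 (not isolated)
Conditions: BnBr (3.3 equiv), K2CO3, DMF, 60 °C; aqueous work-up, crude ester; KOH, MeOH/THF/H2O, 65 °C; then HCl
Reagents that add atoms: benzyl bromide BrCc1ccccc1; potassium hydroxide [K+].[OH-]
Why: Williamson O-alkylation of both phenols and the carboxylate, then saponification, which cleaves only the benzyl ester and leaves the two aryl benzyl ethers.

**Step 2**
Reactants: 3 2,5-bis(benzyloxy)benzoic acid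
Product: 4 2,5-bis(benzyloxy)benzoyl chloride
Conditions: (COCl)2 (1.5 equiv), DMF (cat.), CH2Cl2, 0 °C → rt; concentrate, use crude
Reagents that add atoms: oxalyl chloride ClC(=O)C(=O)Cl
Why: Acid chloride formation through the catalytic Vilsmeier-type chloroiminium species; by-products are volatile and aryl benzyl ethers tolerate the conditions.

**Step 3**
Reactants: 4 2,5-bis(benzyloxy)benzoyl chloride; 5 1-(2,4,6-trihydroxyphenyl)ethanone (dried)
Product: 7 2-[2,5-bis(benzyloxy)phenyl]-5,7-dihydroxy-4H-chromen-4-one, via 1,3-diketone 6 (not isolated)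
Conditions: 5, LiHMDS (4.2 equiv), THF, −78 → −10 °C; 4, −78 °C → rt; aq. HCl quench, solvent switch, crude diketone; AcOH, H2SO4 (0.5 vol %), 80 °C
Reagents that add atoms: none
Why: Claisen-type C-acylation of the lithium polyanion of 5 (three phenoxides plus the ketone enolate, the enolate carbon being the most nucleophilic site) gives diketone 6, and acid-catalysed cyclodehydration closes the pyranone. The two ortho-hydroxyls of the symmetric ring are equivalent and the B-ring ortho oxygen is benzylated, so only one chromone can form.

**Step 4**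
Reactants: 7 2-[2,5-bis(benzyloxy)phenyl]-5,7-dihydroxy-4H-chromen-4-one
Product: 8 2-[2,5-bis(benzyloxy)phenyl]-6,8-dibromo-5,7-dihydroxy-4H-chromen-4-one
Conditions: NBS (2.05 equiv), DMF, 0 °C → rt, dark
Reagents that add atoms: N-bromosuccinimide O=C1CCC(=O)N1Br
Why: Electrophilic aromatic bromination. C6 and C8 are each ortho/para to two free oxygen donors and react far faster than the dialkoxy B ring on the electron-poor C2 or than C3, so two equivalents should stop at the 6,8-dibromide.

**Step 5**
Reactants: 8 2-[2,5-bis(benzyloxy)phenyl]-6,8-dibromo-5,7-dihydroxy-4H-chromen-4-one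
Product: 9 2-[2,5-bis(benzyloxy)phenyl]-5,7-dihydroxy-6,8-dimethoxy-4H-chromen-4-one
Conditions: NaOMe (15 equiv, 25 wt % in MeOH), CuBr (0.3 equiv), DMF, 105 °C, Ar; then 1 M HCl
Reagents that add atoms: sodium methoxide [Na+].[O-]C
Why: Ullmann-type Cu(I)-mediated methoxylation of both aryl bromides on the phenoxide dianion, with close precedent on 6,8-dibromo-5,7-dihydroxyflavones. The dianion shields the pyranone from methoxide, and because C6 and C8 receive the same group any Wessely–Moser opening and re-closure is degenerate.

**Step 6**
Reactants: 9 2-[2,5-bis(benzyloxy)phenyl]-5,7-dihydroxy-6,8-dimethoxy-4H-chromen-4-one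
Product: 10 2-(2,5-dihydroxyphenyl)-5,7-dihydroxy-6,8-dimethoxy-4H-chromen-4-one
Conditions: H2 (1 atm), 10 % Pd/C, THF/MeOH, rt; filter under Ar, use at once
Reagents that add atoms: none
Why: Hydrogenolysis of the two aryl benzyl ethers. Aryl methyl ethers are inert and the conjugated C2=C3 bond of a flavone is reduced much more slowly under these conditions.

**Step 7**
Reactants: 10 2-(2,5-dihydroxyphenyl)-5,7-dihydroxy-6,8-dimethoxy-4H-chromen-4-one
Product: 13 5,7,3′,6′-tetrahydroxy-6,8,2′-trimethoxyflavone (target), via flavonyl-p-benzoquinone 11 (not isolated), via methoxy-p-quinone 12 (not isolated)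
Conditions: Ag2O (4 equiv), MeOH/THF 4:1, rt, dark, Ar; filter (Celite); then Na2S2O4, EtOAc/H2O, rt
Reagents that add atoms: methanol CO
Why: Proposed new method: Ag2O takes two electrons and two protons from the only para-dihydroxy pair of 10 (C3′-OH/C6′-OH) to give p-quinone 11; ring A has no ortho- or para-dihydroxy pair, its phenols are deactivated by the C4 carbonyl, and it cannot become a quinone without losing a methyl group, so it should stay untouched. In 11, C2′ is β to the C6′ carbonyl through C1′=C2′ and is also the terminus of the vinylogous acceptor C2′=C1′–C2=C3–C4=O, so the anion formed when methanol adds there is delocalised over O6′ and over the pyranone carbonyl, whereas addition at C4′ or C5′ is supported by one quinone carbonyl only. This is the regiochemistry known for hetero-nucleophiles adding at C3 of 2-acyl- and 2-alkoxycarbonyl-1,4-benzoquinones, and the reaction type (alcohol addition to a p-quinone, then enolisation to the hydroquinone) is the classical quinone alkoxylation; what is new is a chromon-2-yl group acting as the directing vinylogous acyl group. Enolisation re-aromatises ring B to the 2′-methoxyhydroquinone, which is more electron-rich than 10 and is therefore oxidised by the excess Ag2O to methoxyquinone 12, so that redox exchange between product and 11 does not limit conversion. In 12 the new methoxy group is a vinylogous ester donor towards C6′=O, and a second addition would have to occur at C5′ without help from the pyranone, so it should be much slower than the first under these Lewis-acid-free conditions. Dithionite then reduces 12 to hydroquinone 13. No ring is closed and no stereocentre is formed; the step needs regioselectivity (C2′ against C4′ and C5′) and chemoselectivity (ring B against ring A), and both follow from the substrate as described.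

## Compound list

1 | 2,5-dihydroxybenzoic acid (gentisic acid) | OC(=O)c1cc(O)ccc1O | starting material
2 | benzyl 2,5-bis(benzyloxy)benzoate | O=C(OCc1ccccc1)c1cc(OCc2ccccc2)ccc1OCc1ccccc1 | intermediate (not isolated)
3 | 2,5-bis(benzyloxy)benzoic acid | OC(=O)c1cc(OCc2ccccc2)ccc1OCc1ccccc1 | intermediate
4 | 2,5-bis(benzyloxy)benzoyl chloride | ClC(=O)c1cc(OCc2ccccc2)ccc1OCc1ccccc1 | intermediate
5 | 1-(2,4,6-trihydroxyphenyl)ethanone | CC(=O)c1c(O)cc(O)cc1O | starting material
6 | 1-[2,5-bis(benzyloxy)phenyl]-3-(2,4,6-trihydroxyphenyl)propane-1,3-dione | O=C(CC(=O)c1cc(OCc2ccccc2)ccc1OCc1ccccc1)c1c(O)cc(O)cc1O | intermediate (not isolated)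
7 | 2-[2,5-bis(benzyloxy)phenyl]-5,7-dihydroxy-4H-chromen-4-one | O=c1cc(-c2cc(OCc3ccccc3)ccc2OCc2ccccc2)oc2cc(O)cc(O)c12 | intermediate
8 | 2-[2,5-bis(benzyloxy)phenyl]-6,8-dibromo-5,7-dihydroxy-4H-chromen-4-one | O=c1cc(-c2cc(OCc3ccccc3)ccc2OCc2ccccc2)oc2c(Br)c(O)c(Br)c(O)c12 | intermediate
9 | 2-[2,5-bis(benzyloxy)phenyl]-5,7-dihydroxy-6,8-dimethoxy-4H-chromen-4-one | O=c1cc(-c2cc(OCc3ccccc3)ccc2OCc2ccccc2)oc2c(OC)c(O)c(OC)c(O)c12 | intermediate
10 | 2-(2,5-dihydroxyphenyl)-5,7-dihydroxy-6,8-dimethoxy-4H-chromen-4-one | O=c1cc(-c2cc(O)ccc2O)oc2c(OC)c(O)c(OC)c(O)c12 | intermediate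
11 | 2-(5,7-dihydroxy-6,8-dimethoxy-4-oxo-4H-chromen-2-yl)cyclohexa-2,5-diene-1,4-dione | O=C1C=CC(=O)C(c2cc(=O)c3c(O)c(OC)c(O)c(OC)c3o2)=C1 | intermediate (not isolated)
12 | 2-(5,7-dihydroxy-6,8-dimethoxy-4-oxo-4H-chromen-2-yl)-3-methoxycyclohexa-2,5-diene-1,4-dione | COC1=C(c2cc(=O)c3c(O)c(OC)c(O)c(OC)c3o2)C(=O)C=CC1=O | intermediate (not isolated)
13 | 5,7,3′,6′-tetrahydroxy-6,8,2′-trimethoxyflavone | COc1c(O)ccc(O)c1-c1cc(=O)c2c(O)c(OC)c(O)c(OC)c2o1 | target

## Step count and risk

Total steps: 7. Longest linear sequence: 7 (from 1; ketone 5 enters in step 3).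

**Step 7 (key step, Proposed new method).** Methanol may add across the unsubstituted C4′=C5′ bond instead of at C2′ if steric shielding by the pyranone, or twisting about C1′–C2 that weakens the vinylogous activation, outweighs the electronic preference. Methoxyquinone 12 may take up a second methanol. The quinones may also be consumed by intermolecular addition of the acidic 7-hydroxyl of another molecule.

Fallback (known chemistry only; the C2′ methoxy group comes in with the B-ring building block instead of being added late). Commercial 2-methoxyhydroquinone (COc1cc(O)ccc1O) is benzylated (BnBr, K2CO3) to 1,4-bis(benzyloxy)-2-methoxybenzene F1. Directed ortho-metalation between the methoxy and benzyloxy groups (n-BuLi, TMEDA, THF, −78 → 0 °C) and carboxylation with CO2 give 3,6-bis(benzyloxy)-2-methoxybenzoic acid F2, and oxalyl chloride gives 3,6-bis(benzyloxy)-2-methoxybenzoyl chloride F3. The fallback sets out from 5. Its polyanion is acylated with F3 and the diketone cyclised as in step 3 to 2-[3,6-bis(benzyloxy)-2-methoxyphenyl]-5,7-dihydroxy-4H-chromen-4-one F4. NBS as in step 4 gives 2-[3,6-bis(benzyloxy)-2-methoxyphenyl]-6,8-dibromo-5,7-dihydroxy-4H-chromen-4-one F5. Copper-mediated methoxylation as in step 5 gives 2-[3,6-bis(benzyloxy)-2-methoxyphenyl]-5,7-dihydroxy-6,8-dimethoxy-4H-chromen-4-one F6. Hydrogenolysis as in step 6 comes back to the route at the target 13.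

**Step 5.** Reductive loss of bromine (protodebromination) or a stalled second substitution may occur on the very electron-rich dianion, and methoxide may open the pyranone ring.

Fallback (formylation and oxidative C→O exchange instead of halogen/alkoxide exchange), setting out from 7. Double Duff formylation (hexamethylenetetramine, AcOH, 100 °C; aq. HCl) gives 2-[2,5-bis(benzyloxy)phenyl]-5,7-dihydroxy-4-oxo-4H-chromene-6,8-dicarbaldehyde F7. Benzylation of both phenols (BnBr, K2CO3, DMF, 80 °C) gives 5,7-bis(benzyloxy)-2-[2,5-bis(benzyloxy)phenyl]-4-oxo-4H-chromene-6,8-dicarbaldehyde F8. Baeyer–Villiger oxidation of the two electron-rich aryl aldehydes (mCPBA, CH2Cl2) and methanolysis of the formates (K2CO3, MeOH) give 5,7-bis(benzyloxy)-2-[2,5-bis(benzyloxy)phenyl]-6,8-dihydroxy-4H-chromen-4-one F9. O-Methylation (MeI, K2CO3, acetone) gives 5,7-bis(benzyloxy)-2-[2,5-bis(benzyloxy)phenyl]-6,8-dimethoxy-4H-chromen-4-one F10. Hydrogenolysis of all four benzyl ethers (H2, Pd/C) comes back to the route at 10.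

**Step 3.** O-Acylation of the phenoxides may compete with C-acylation by the ortho-substituted aroyl chloride, a second acylation may occur, and partial loss of the ortho benzyl ether in hot acid could be followed by closure from the wrong ring.

Fallback (the pyranone is built onto a phenol instead of from the acetophenone), setting out from 4. Acylation of magnesium ethyl malonate (potassium ethyl malonate, MgCl2, Et3N, MeCN; aq. HCl, decarboxylation) gives ethyl 3-[2,5-bis(benzyloxy)phenyl]-3-oxopropanoate F11. Mentzer thermal condensation of F11 with commercial phloroglucinol (Oc1cc(O)cc(O)c1; neat, 220–240 °C, short time) forms the C4–C4a and O1–C2 bonds and comes back to the route at 7.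

## Further compounds

F1 | step 7 | 1,4-bis(benzyloxy)-2-methoxybenzene | COc1cc(OCc2ccccc2)ccc1OCc1ccccc1
F2 | step 7 | 3,6-bis(benzyloxy)-2-methoxybenzoic acid | COc1c(C(=O)O)c(OCc2ccccc2)ccc1OCc1ccccc1
F3 | step 7 | 3,6-bis(benzyloxy)-2-methoxybenzoyl chloride | COc1c(C(=O)Cl)c(OCc2ccccc2)ccc1OCc1ccccc1
F4 | step 7 | 2-[3,6-bis(benzyloxy)-2-methoxyphenyl]-5,7-dihydroxy-4H-chromen-4-one | COc1c(OCc2ccccc2)ccc(OCc2ccccc2)c1-c1cc(=O)c2c(O)cc(O)cc2o1
F5 | step 7 | 2-[3,6-bis(benzyloxy)-2-methoxyphenyl]-6,8-dibromo-5,7-dihydroxy-4H-chromen-4-one | COc1c(OCc2ccccc2)ccc(OCc2ccccc2)c1-c1cc(=O)c2c(O)c(Br)c(O)c(Br)c2o1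
F6 | step 7 | 2-[3,6-bis(benzyloxy)-2-methoxyphenyl]-5,7-dihydroxy-6,8-dimethoxy-4H-chromen-4-one | COc1c(OCc2ccccc2)ccc(OCc2ccccc2)c1-c1cc(=O)c2c(O)c(OC)c(O)c(OC)c2o1
F7 | step 5 | 2-[2,5-bis(benzyloxy)phenyl]-5,7-dihydroxy-4-oxo-4H-chromene-6,8-dicarbaldehyde | O=Cc1c(O)c(C=O)c2oc(-c3cc(OCc4ccccc4)ccc3OCc3ccccc3)cc(=O)c2c1O
F8 | step 5 | 5,7-bis(benzyloxy)-2-[2,5-bis(benzyloxy)phenyl]-4-oxo-4H-chromene-6,8-dicarbaldehyde | O=Cc1c(OCc2ccccc2)c(C=O)c2oc(-c3cc(OCc4ccccc4)ccc3OCc3ccccc3)cc(=O)c2c1OCc1ccccc1
F9 | step 5 | 5,7-bis(benzyloxy)-2-[2,5-bis(benzyloxy)phenyl]-6,8-dihydroxy-4H-chromen-4-one | Oc1c(OCc2ccccc2)c(O)c2oc(-c3cc(OCc4ccccc4)ccc3OCc3ccccc3)cc(=O)c2c1OCc1ccccc1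
F10 | step 5 | 5,7-bis(benzyloxy)-2-[2,5-bis(benzyloxy)phenyl]-6,8-dimethoxy-4H-chromen-4-one | COc1c(OCc2ccccc2)c(OC)c2oc(-c3cc(OCc4ccccc4)ccc3OCc3ccccc3)cc(=O)c2c1OCc1ccccc1
F11 | step 3 | ethyl 3-[2,5-bis(benzyloxy)phenyl]-3-oxopropanoate | CCOC(=O)CC(=O)c1cc(OCc2ccccc2)ccc1OCc1ccccc1
A1 | alternative 1 | 1-[4,6-bis(benzyloxy)-2-hydroxy-3,5-dimethoxyphenyl]ethanone | CC(=O)c1c(O)c(OC)c(OCc2ccccc2)c(OC)c1OCc1ccccc1
A2 | alternative 1 | 3,6-bis(benzyloxy)-2-methoxybenzaldehyde | COc1c(C=O)c(OCc2ccccc2)ccc1OCc1ccccc1
A3 | alternative 1 | (E)-1-[4,6-bis(benzyloxy)-2-hydroxy-3,5-dimethoxyphenyl]-3-[3,6-bis(benzyloxy)-2-methoxyphenyl]prop-2-en-1-one | COc1c(OCc2ccccc2)ccc(OCc2ccccc2)c1/C=C/C(=O)c1c(O)c(OC)c(OCc2ccccc2)c(OC)c1OCc1ccccc1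
A4 | alternative 1 | 5,7-bis(benzyloxy)-2-[3,6-bis(benzyloxy)-2-methoxyphenyl]-6,8-dimethoxy-4H-chromen-4-one | COc1c(OCc2ccccc2)ccc(OCc2ccccc2)c1-c1cc(=O)c2c(OCc3ccccc3)c(OC)c(OCc3ccccc3)c(OC)c2o1
A5 | alternative 2 | 5,7-bis(benzyloxy)-6,8-dimethoxy-4H-chromen-4-one | COc1c(OCc2ccccc2)c(OC)c2occc(=O)c2c1OCc1ccccc1
A6 | alternative 2 | [5,7-bis(benzyloxy)-6,8-dimethoxy-4-oxo-4H-chromen-2-yl]zinc chloride | COc1c(OCc2ccccc2)c(OC)c2oc([Zn]Cl)cc(=O)c2c1OCc1ccccc1
A7 | alternative 2 | 1,4-bis(benzyloxy)-3-iodo-2-methoxybenzene | COc1c(I)c(OCc2ccccc2)ccc1OCc1ccccc1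
A8 | alternative 3 | 5,7-dihydroxy-2-(2-hydroxy-6-methoxyphenyl)-6,8-dimethoxy-4H-chromen-4-one | COc1cccc(O)c1-c1cc(=O)c2c(O)c(OC)c(O)c(OC)c2o1
A9 | alternative 3 | 4-hydroxy-2-methoxy-3-(5,7-dihydroxy-6,8-dimethoxy-4-oxo-4H-chromen-2-yl)phenyl hydrogen sulfate | COc1c(OS(=O)(=O)O)ccc(O)c1-c1cc(=O)c2c(O)c(OC)c(O)c(OC)c2o1
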